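All runs were computed for an exercise.

4 questions stood open when I handed you the north, east and south-west flasks.

| setting | violet | blue | teal | north | east | south-west |
|---|---|---|---|---|---|---|
| electrophile | 0.20 M | 0.20 M | 0.20 M | 0.20 M | 0.20 M | 0.20 M |
| free base | 0.53 M | 0.73 M | 0.96 M | 1.00 M | 0.600 M | 0.780 M |
| protonated nucleophile | 0.16 M | 0.16 M | 0.16 M | 0.160 M | 0.160 M | 0.160 M |
| remark | run made earlier | run made earlier | run made earlier |  |  |  |
| time |  |  |  | 6.0 d | 6.0 d | 6.0 d |

| run | time / d | electrophile / % | product / % |
|---|---|---|---|
| violet | 0.833 | 33.0 | 66.7 |
| violet | 1.67 | 20.8 | 79.0 |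
| violet | 2.50 | 16.8 | 78.2 |
| violet | 3.00 | 21.2 | 81.5 |
| blue | 0.417 | 47.0 | 52.7 |
| blue | 1.04 | 24.1 | 75.1 |
| blue | 2.08 | 20.8 | 80.6 |
| blue | 3.00 | 21.0 | 79.4 |
| teal | 0.250 | 58.0 | 39.8 |
| teal | 0.500 | 40.5 | 58.6 |
| teal | 1.25 | 23.9 | 78.9 |
| teal | 3.00 | 20.6 | 78.2 |

(each reading ± 1 percentage point)

- the numbers in the tables scatter with a standard deviation of 1 percentage point

* part of the electrophile that has reacted at the end, north
* part of the electrophile that has reacted at the end, east
* part of the electrophile that has reacted at the end, south-west
* what raising the concentration of free base from its lowest to its highest value here does to the part of the electrophile that has reacted (changes below 5 percentage points count as none) (it falls / no change / it rises)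

I carried one number to the bench: the ceiling, c(protonated nucleophile) charged over c(electrophile) charged, 80.0%, which assumes that one protonated nucleophile serves one electrophile, so that the protonated nucleophile is the limiting reagent, since its charge was 0.160 M against 0.20 M. The earlier runs supported this reading: at 3.00 d the violet, blue and teal runs read 81.5%, 79.4% and 78.2% of product, with a scatter of 1 point, although c(free base) rose from 0.53 M to 0.96 M. The pace differed between the runs, for teal read 78.9% of product at 1.25 d, while violet read 79.0% at 1.67 d. I told you to expect about 80.0% reacted in north, east and south-west at 6.0 d, twice the time of those last readings, with about 20.0% of the electrophile still there. I asked you not to add free base in the hope of a higher end point, and not to alter c(protonated nucleophile) or c(electrophile), the two charges whose ratio is the ceiling.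

The forecast gave 80%, 80% and 80%, with no change, in its words: “So the nucleophile is limiting, rather than an equilibrium that would shift with base.”

The flasks gave 80.0%, 80.0% and 80.0%, with no change.

    electrophile + nucleophile → acid set free + product (k = 2.67 M⁻¹ h⁻¹)
    nucleophile + acid set free ⇌ protonated nucleophile, settled at all times (K = 180 M⁻¹)
    acid set free + free base ⇌ salt of the base (K = 1.00 × 10⁵ M⁻¹, k = 2.45 M⁻¹ h⁻¹)
    acid set free → by-product carried off (k = 0.121 h⁻¹)

Left ten times as long, north still stood at 80.0%. When c(protonated nucleophile) in a neighbour of south-west was cut to 0.096 M, the ceiling fell to 48.0%, and that neighbour gave 48.0%, with 52% of its electrophile left at 6.00 d.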